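**Plan**

1. Numbering (eremophilane type): ring A = C1–C5 and C10, ring B = C5–C10; oxygen on C3 and C9, ketone C8, isopropylidene (C11) on C7, methyl groups on C4 and C5; β = the face of the C5 methyl.
2. Cuts: (a) the C3–O ester bond (diol 17 + trienoic acid 22); (b) C7=C11 (aldol with acetone); (c) ring A along C1–C10 and C4–C5, a Diels–Alder cut that leaves 3-methylcyclohex-2-enone (ring B) and a 3-silyloxy-1,3-pentadiene.
3. Enabling feature: in ring A the C3 oxygen lies 1,4 to C10, C10 is α to the C9 oxygen of ring B, and the quaternary C5 (β to C9) is bonded to the methyl-bearing C4 next to C3. Ring A is therefore the enol-ether cyclohexene retron of a 2-oxy-diene (C1=C2–C3(O)=C4–CH3) adding to an enone (C10=C5, C9=O) in the electronically matched sense.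
4. Forward: ring B is bought; ring A is closed on it by the enantioselective [4+2] (step 2); ring B is then re-functionalised (9-ketone → 7-en-9-one → 8-en-9-yl triflate → 8-ene → 8α,9α-diol → 9α-hydroxy-8-ketone → 7-isopropylidene); the side chain is attached last.
5. Stereochemistry: only the quaternary C5 is set by the catalyst. C4 and C10 are equilibrated to the trans-fused, equatorial-methyl isomer (step 4); the 3α-OH comes from thermodynamic dissolving-metal reduction (step 5); the 9α-OH from osmylation anti to the C5 methyl (step 7); the alkene geometries from syn-carbometalation and the Heck reaction.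

Key step: step 2

Assumption: the (S)-configured oxazaborolidine is taken to shield the enone face that leads to adduct 4 with the C5 configuration of the target; if the sense of induction proves opposite, the (R)-configured catalyst is used and nothing else changes.

**Route**

Step 1
Reactants: 1 pent-1-en-3-one
Product: 2 (Z)-triisopropyl(penta-1,3-dien-3-yloxy)silane
Conditions: TIPSOTf, Et3N, Et2O, 0 °C → rt
Reagents that add atoms: triisopropylsilyl trifluoromethanesulfonate, CC(C)[Si](C(C)C)(C(C)C)OS(=O)(=O)C(F)(F)F
Why: Silyl triflate/amine enolisation of the ethyl ketone (silyl enol ether formation) removes an α'-proton and should give the 2-silyloxydiene as the Z enol ether (methyl cis to oxygen), the isomer normally formed from ethyl ketones under these conditions and the one whose s-cis conformer is unhindered.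

Step 2
Reactants: 2 (Z)-triisopropyl(penta-1,3-dien-3-yloxy)silane; 3 3-methylcyclohex-2-en-1-one
Product: 4 cis-fused adduct 4α,5β-dimethyl-3-(triisopropylsilyloxy)-10β-H-decal-2-en-9-one
Conditions: (S)-3,3-diphenyl-1-(2-methylphenyl)tetrahydro-1H,3H-pyrrolo[1,2-c][1,3,2]oxazaborole (C24H24BNO, 20 mol %) pre-mixed with AlBr3 (16 mol %), CH2Cl2, −78 → −20 °C
Reagents that add atoms: none
Why: Proposed new method: the AlBr3-activated chiral oxazaborolidine binds the C9 carbonyl of 3 (with the α-C–H···O contact at C10 known for its complexes of cyclohex-2-enone), and the electron-rich C4 terminus of diene 2 attacks the β-carbon C5 in a highly asynchronous endo [4+2] (in the limit a Mukaiyama–Michael addition followed by closure of the silyloxyallyl cation onto C10), so that the C4–C5 and C1–C10 bonds form in one operation. The closest known reaction types are the AlBr3/AlMe3-promoted Diels–Alder reactions of hindered 2-silyloxydienes with 3-methylcyclohex-2-enone (racemic) and the oxazaborolidinium-catalysed enantioselective Diels–Alder reactions of 2-silyloxydienes with cyclohex-2-enone and quinones; the new element is enantiocontrol on a β,β-disubstituted enone. Ring A is closed by intermolecular [4+2] cycloaddition, suprafacial on the enone, which gives the cis ring fusion. The quaternary C5 is set by the catalyst, which blocks one enone face; C10 follows from suprafacial addition (H cis to the C5 methyl) and C4 from the endo approach (methyl anti to the C5 methyl), and since C4 and C10 are both equilibrated in step 4 only the C5 configuration has to be secured here. The step needs regioselectivity and enantioface selectivity: the 3-silyloxy group makes C4 the nucleophilic diene terminus, which pairs with the electrophilic β-carbon C5 and overrides the weaker bias of the terminal methyl, and the facial bias comes from the catalyst alone because 3 has no stereocentre.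

Step 3
Reactants: 4 cis-fused adduct
Product: 6 4α,5β-dimethyl-3-(triisopropylsilyloxy)-10β-H-decala-2,7-dien-9-one, via lithium enolate 5 (not isolated)
Conditions: LiN(i-Pr)2, THF, −78 °C; then PhS(Cl)=N-t-Bu, −78 °C
Reagents that add atoms: none
Why: Kinetic deprotonation should occur at the C8 methylene (C10 is a ring-fusion methine) and the lithium enolate is dehydrogenated by the sulfinimidoyl chloride (S-sulfenylation then syn-elimination, a known one-pot ketone-to-enone method), which marks ring B so that the two carbonyl groups stay distinguishable after step 4; the silyl enol ether is inert to both reagents and no stereocentre is formed.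

Step 4
Reactants: 6 dienone silyl enol ether
Product: 8 trans-fused 4β,5β-dimethyl-10α-H-decal-7-ene-3,9-dione, via cis-fused enedione 7 (not isolated)
Conditions: aq. HF, MeCN, 0 °C; then NaOMe (cat.), MeOH, rt
Reagents that add atoms: none
Why: Protodesilylation of the enol ether unveils the C3 ketone, and base-mediated epimerisation at C4 (α to C3=O) and C10 (α' to the enone) should funnel the material to the thermodynamic isomer, expected to be trans-fused with an equatorial 4β-methyl because the axial C5 methyl then meets a single syn-axial hydrogen (C3, C7 and C9 are trigonal), in line with 5α-configured 6-oxo steroids and friedelin-type 4-methyl-3-ketones.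

Step 5
Reactants: 8 trans-fused enedione
Product: 10 3α-hydroxy-4β,5β-dimethyl-10α-H-decal-8-en-9-yl trifluoromethanesulfonate, via dilithium alkoxide enolate 9 (not isolated)
Conditions: Li (4.2 equiv), NH3(l)–THF, t-BuOH (2 equiv), −78 → −33 °C; NH3 removed; PhNTf2, THF, 0 °C
Reagents that add atoms: N-phenylbis(trifluoromethanesulfonimide), O=S(=O)(N(c1ccccc1)S(=O)(=O)C(F)(F)F)C(F)(F)F
Why: Dissolving-metal reduction does two jobs at once: the enone takes up two electrons and one proton to give regiospecifically the C8=C9 lithium enolate, which is not reduced further, while the C3 ketone is reduced by electron transfer to the thermodynamically favoured equatorial 3α-alkoxide (trans to the C4 methyl, whereas hydride reagents would be steered to the axial alcohol by the syn-axial C5 methyl); the triflimide then sulfonylates the enolate oxygen in preference to the hindered alkoxide (enolate O-triflation).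

Step 6
Reactants: 10 enol triflate
Product: 11 4β,5β-dimethyl-10α-H-decal-8-en-3α-ol
Conditions: Pd(OAc)2 (cat.), PPh3, HCO2H, Bu3N, DMF, 60 °C
Reagents that add atoms: none
Why: Palladium-catalysed formate reduction of the enol triflate (oxidative addition to zerovalent palladium, formate-to-hydride exchange with loss of CO2, reductive elimination) replaces OTf by H and leaves the C8=C9 alkene in place; the free alcohol is tolerated and no stereocentre is touched.

Step 7
Reactants: 11 alkenol
Product: 12 4β,5β-dimethyl-10α-H-decalin-3α,8α,9α-triol
Conditions: OsO4 (cat.), N-methylmorpholine N-oxide, acetone–H2O, rt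
Reagents that add atoms: osmium tetroxide (catalytic oxygen carrier), O=[Os](=O)(=O)=O; N-methylmorpholine N-oxide, C[N+]1([O-])CCOCC1; water, O
Why: Upjohn dihydroxylation: OsO4 should add suprafacially to the less hindered α face, anti to the axial C5 methyl that lies 1,3 to C9, to give the 8α,9α-diol, which fixes the equatorial 9α-hydroxyl of the target.

Step 8
Reactants: 12 triol
Product: 14 3α,9α-dihydroxy-4β,5β-dimethyl-10α-H-decalin-8-one, via stannylene acetal 13 (not isolated)
Conditions: Bu2SnO, toluene, reflux (−H2O); then Br2, CH2Cl2, 4 Å molecular sieves, rt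
Reagents that add atoms: none
Why: Brominolysis of the dibutylstannylene acetal of a cis-diol oxidises the axial hydroxyl (here C8–OH, whose equatorial carbinol hydrogen is exposed, whereas H-9 is axial and shielded by the C5 methyl) to the ketone without C–C cleavage, and the isolated 3-OH does not form a stannylene; the C9 stereocentre is kept and is in any case the more stable equatorial epimer of the α-ketol.

Step 9
Reactants: 14 hydroxy ketone
Product: 16 3α,9α-dihydroxy-7α-(2-hydroxypropan-2-yl)-4β,5β-dimethyl-10α-H-decalin-8-one, via trilithium salt 15 (not isolated)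
Conditions: LiN(i-Pr)2 (3.3 equiv), THF, −78 → −40 °C; acetone, −78 °C; H2O quench at −78 °C
Reagents that add atoms: acetone, CC(C)=O
Why: Aldol addition: two equivalents of base are consumed by the hydroxyls and the third should enolise the C8 ketone towards the C7 methylene (C9–H sits next to an alkoxide), and the enolate adds to acetone; the C7 stereocentre formed here (drawn α, equatorial) is of no consequence since it is removed in step 10.

Step 10
Reactants: 16 aldol
Product: 17 3α,9α-dihydroxy-4β,5β-dimethyl-7-(propan-2-ylidene)-10α-H-decalin-8-one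
Conditions: p-toluenesulfonic acid monohydrate (cat.), CH2Cl2, rt
Reagents that add atoms: none
Why: Acid-catalysed dehydration of the tertiary β-hydroxy ketone through its enol (completion of the aldol condensation) should give the conjugated tetrasubstituted C7=C11 alkene, while the secondary alcohols are not ionised under these mild conditions.

Step 11
Reactants: 18 (E)-oct-2-enal
Product: 19 (E)-non-3-en-1-yne
Conditions: Me3SiCHN2, LiN(i-Pr)2, THF, −78 °C; then 18, −78 °C → rt
Reagents that add atoms: (trimethylsilyl)diazomethane, C[Si](C)(C)C=[N+]=[N-]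
Why: Colvin rearrangement: 1,2-addition of lithiated trimethylsilyldiazomethane to the aldehyde, Peterson-type loss of silanolate, loss of N2 and 1,2-hydrogen shift of the alkylidene carbene give the terminal enyne with the E-alkene untouched.

Step 12
Reactants: 19 (E)-non-3-en-1-yne
Product: 21 (1E,3E)-1-iodo-2-methylnona-1,3-diene, via alkenylalane 20 (not isolated)
Conditions: AlMe3, Cp2ZrCl2 (cat.), CH2Cl2, 0 °C → rt; then I2, THF, −30 → 0 °C
Reagents that add atoms: trimethylaluminium, C[Al](C)C; iodine, II
Why: Zirconium-catalysed methylalumination (Negishi carboalumination) adds CH3 and Al syn across the terminal alkyne with CH3 on the internal carbon, and iodinolysis of the C–Al bond with retention gives the (1E,3E)-dienyl iodide, which fixes the trisubstituted alkene of the side chain.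

Step 13
Reactants: 21 (1E,3E)-1-iodo-2-methylnona-1,3-diene
Product: 22 (2E,4E,6E)-5-methyldodeca-2,4,6-trienoic acid
Conditions: acrylic acid, Pd(OAc)2 (cat.), K2CO3, Bu4NCl, DMF, rt; acidic work-up
Reagents that add atoms: acrylic acid, C=CC(=O)O
Why: Heck reaction under phase-transfer conditions: oxidative addition with retention, syn-insertion of acrylate and syn-β-hydride elimination should create the 2E-alkene and deliver the trienoic acid directly.

Step 14
Reactants: 17 diol enone; 22 (2E,4E,6E)-5-methyldodeca-2,4,6-trienoic acid
Product: 24 target ester, via mixed anhydride 23 (not isolated)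
Conditions: 2,4,6-trichlorobenzoyl chloride, Et3N, toluene, rt; then 17, 4-(dimethylamino)pyridine, toluene, 0 °C → rt
Reagents that add atoms: none
Why: Yamaguchi esterification: the bulky mixed anhydride should acylate the equatorial 3-OH, an ordinary secondary alcohol, faster than the 9-OH, which is deactivated by the adjacent carbonyl group (inductive effect and intramolecular hydrogen bond); no stereocentre is involved.

**Compound list**

1 | pent-1-en-3-one | CCC(=O)C=C | starting material
2 | (Z)-triisopropyl(penta-1,3-dien-3-yloxy)silane | C/C=C(/C=C)O[Si](C(C)C)(C(C)C)C(C)C | intermediate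
3 | 3-methylcyclohex-2-en-1-one | CC1=CC(=O)CCC1 | starting material
4 | cis-fused adduct: 4α,5β-dimethyl-3-(triisopropylsilyloxy)-10β-H-decal-2-en-9-one | CC(C)[Si](C(C)C)(C(C)C)OC1=CC[C@@H]2C(=O)CCC[C@]2(C)[C@@H]1C | intermediate
5 | lithium C8=C9 enolate of 4 (9-OLi) | CC(C)[Si](C(C)C)(C(C)C)OC1=CC[C@@H]2C(O[Li])=CCC[C@]2(C)[C@@H]1C | intermediate
6 | 4α,5β-dimethyl-3-(triisopropylsilyloxy)-10β-H-decala-2,7-dien-9-one | CC(C)[Si](C(C)C)(C(C)C)OC1=CC[C@@H]2C(=O)C=CC[C@]2(C)[C@@H]1C | intermediate
7 | cis-fused enedione: 4α,5β-dimethyl-10β-H-decal-7-ene-3,9-dione | O=C1CC[C@@H]2C(=O)C=CC[C@]2(C)[C@@H]1C | intermediate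
8 | trans-fused enedione: 4β,5β-dimethyl-10α-H-decal-7-ene-3,9-dione | O=C1CC[C@H]2C(=O)C=CC[C@]2(C)[C@H]1C | intermediate
9 | dilithium salt: 3α-alkoxide and C8=C9 enolate (3-OLi, 9-OLi) of the reduced enedione | [Li]O[C@@H]1CC[C@H]2C(O[Li])=CCC[C@]2(C)[C@H]1C | intermediate
10 | 3α-hydroxy-4β,5β-dimethyl-10α-H-decal-8-en-9-yl trifluoromethanesulfonate | O[C@@H]1CC[C@H]2C(OS(=O)(=O)C(F)(F)F)=CCC[C@]2(C)[C@H]1C | intermediate
11 | 4β,5β-dimethyl-10α-H-decal-8-en-3α-ol | O[C@@H]1CC[C@H]2C=CCC[C@]2(C)[C@H]1C | intermediate
12 | 4β,5β-dimethyl-10α-H-decalin-3α,8α,9α-triol | O[C@@H]1CC[C@H]2[C@H](O)[C@H](O)CC[C@]2(C)[C@H]1C | intermediate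
13 | 8,9-O-dibutylstannylene acetal of 12 | O[C@@H]1CC[C@H]2[C@@H]3O[Sn](CCCC)(CCCC)O[C@@H]3CC[C@]2(C)[C@H]1C | intermediate
14 | 3α,9α-dihydroxy-4β,5β-dimethyl-10α-H-decalin-8-one | O[C@@H]1CC[C@H]2[C@H](O)C(=O)CC[C@]2(C)[C@H]1C | intermediate
15 | trilithium salt of 14 (3-OLi, 9-OLi, C7=C8 enolate 8-OLi) | [Li]O[C@@H]1CC[C@H]2[C@H](O[Li])C(O[Li])=CC[C@]2(C)[C@H]1C | intermediate
16 | 3α,9α-dihydroxy-7α-(2-hydroxypropan-2-yl)-4β,5β-dimethyl-10α-H-decalin-8-one | O[C@@H]1CC[C@H]2[C@H](O)C(=O)[C@H](C(C)(C)O)C[C@]2(C)[C@H]1C | intermediate
17 | 3α,9α-dihydroxy-4β,5β-dimethyl-7-(propan-2-ylidene)-10α-H-decalin-8-one | O[C@@H]1CC[C@H]2[C@H](O)C(=O)C(=C(C)C)C[C@]2(C)[C@H]1C | intermediate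
18 | (E)-oct-2-enal | CCCCC/C=C/C=O | starting material
19 | (E)-non-3-en-1-yne | CCCCC/C=C/C#C | intermediate
20 | dimethyl[(1E,3E)-2-methylnona-1,3-dien-1-yl]alane | CCCCC/C=C/C(C)=C/[Al](C)C | intermediate
21 | (1E,3E)-1-iodo-2-methylnona-1,3-diene | CCCCC/C=C/C(C)=C/I | intermediate
22 | (2E,4E,6E)-5-methyldodeca-2,4,6-trienoic acid | CCCCC/C=C/C(C)=C/C=C/C(=O)O | intermediate
23 | mixed anhydride of 22 with 2,4,6-trichlorobenzoic acid | CCCCC/C=C/C(C)=C/C=C/C(=O)OC(=O)c1c(Cl)cc(Cl)cc1Cl | intermediate
24 | (1R,2R,4aR,5S,8aR)-5-hydroxy-1,8a-dimethyl-6-oxo-7-(propan-2-ylidene)decahydronaphthalen-2-yl (2E,4E,6E)-5-methyldodeca-2,4,6-trienoate (3α-acyloxy-9α-hydroxy-8-ketone in the numbering of the plan) | CCCCC/C=C/C(C)=C/C=C/C(=O)O[C@@H]1CC[C@H]2[C@H](O)C(=O)C(=C(C)C)C[C@]2(C)[C@H]1C | target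

**Count and risks**

Total step count: 14. Longest linear sequence: 11 steps (steps 1–10 and 14); steps 11–13 build the side chain separately.

Steps most likely to fail:

Step 2 (proposed new method). The chiral Lewis acid may activate the β,β-disubstituted enone too weakly, or discriminate its two faces poorly. The fallback sets out from 2 and 3 and runs the cycloaddition with the achiral mixed Lewis acid AlBr3/AlMe3 (toluene–CH2Cl2, −5 °C), a combination known to drive Diels–Alder reactions between hindered 2-silyloxydienes and 3-methylcyclohex-2-enone. This should give 4 as the racemate, that is, together with the enantiomer of 4 F1. The two are separated by preparative chromatography on a chiral stationary phase (cellulose tris(3,5-dimethylphenylcarbamate), supercritical CO2/2-propanol), and the route is rejoined at 4.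

Step 9. Proton transfer from acetone to the polylithiated enolate, poor solubility of the trianion, or reversal of the aldol addition may stall the reaction. The fallback sets out from 14 and first masks both hydroxyls (Me3SiCl, imidazole, CH2Cl2) as the 3,9-bis(trimethylsilyl) ether of 14 F2. One equivalent of LiN(i-Pr)2 (THF, −78 °C) then gives the C7=C8 lithium enolate of the bis-silyl ether F3, a simple mono-enolate of the kind used for acetone aldols on decalones. It is added to excess acetone at −78 °C to give the bis(trimethylsilyl) ether of aldol 16 F4. Dilute HCl in THF on work-up removes both silyl groups, and the route is rejoined at 16.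

Step 14. Acylation may also occur at the C9 hydroxyl, giving mixtures of mono- and diesters. The fallback sets out from 17 and 22 and acylates both hydroxyls with an excess of mixed anhydride 23 and 4-(dimethylamino)pyridine to give the 3,9-bis[(2E,4E,6E)-5-methyldodeca-2,4,6-trienoate] of 17 F5. The ester at C9 is activated by the neighbouring ketone and is cleaved selectively by brief methanolysis (K2CO3, MeOH, 0 °C), which returns the route at 24.

**Further compounds**

F1 | step 2 | enantiomer of adduct 4 | CC(C)[Si](C(C)C)(C(C)C)OC1=CC[C@H]2C(=O)CCC[C@@]2(C)[C@H]1C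
F2 | step 9 | 3,9-bis(trimethylsilyl) ether of 14 | C[Si](C)(C)O[C@@H]1CC[C@H]2[C@H](O[Si](C)(C)C)C(=O)CC[C@]2(C)[C@H]1C
F3 | step 9 | C7=C8 lithium enolate of the bis-silyl ether | C[Si](C)(C)O[C@@H]1CC[C@H]2[C@H](O[Si](C)(C)C)C(O[Li])=CC[C@]2(C)[C@H]1C
F4 | step 9 | 3,9-bis(trimethylsilyl) ether of aldol 16 | C[Si](C)(C)O[C@@H]1CC[C@H]2[C@H](O[Si](C)(C)C)C(=O)[C@H](C(C)(C)O)C[C@]2(C)[C@H]1C
F5 | step 14 | 3,9-bis[(2E,4E,6E)-5-methyldodeca-2,4,6-trienoate] of 17 | CCCCC/C=C/C(C)=C/C=C/C(=O)O[C@@H]1CC[C@H]2[C@H](OC(=O)/C=C/C=C(C)/C=C/CCCCC)C(=O)C(=C(C)C)C[C@]2(C)[C@H]1C
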